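## Analysis of the target

Target 19 is the methyl ester of a linear tridepside in which three 2,4-dioxygenated 6-methylbenzoyl (orsellinate) rings, A, B and C, are joined head to tail by two aryl ester bonds: the carbonyl of ring A to O4 of ring B, and the carbonyl of ring B to O4 of ring C, which ends in the methyl ester. There is no stereocentre and no ring to construct, so the problem is how two ester C–O bonds and four free phenols are delivered. Each carbonyl carbon lies between an ortho oxygen and an ortho methyl group and is shielded against the tetrahedral addition that ordinary acylation needs. The finished aryl esters, in contrast, are activated esters that transesterify, migrate or cleave under alkoxide, hydroxide or hot phenoxide. On every ring the 2-hydroxyl is hydrogen-bonded to its own carbonyl and is less nucleophilic than the 4-hydroxyl; this allows selective work at O4, but each O2 must still be capped before any step that cannot tolerate a free phenol. The caps have to leave at the end under neutral conditions, which points to benzyl ethers and hydrogenolysis. The plan rests on the neighbouring pair C4–O / C3–H of ring C beside the oxygen on C2: a 3,4-didehydro ring C flanked by that oxygen is polarised so that an oxygen nucleophile enters at C4 and hydrogen ends on C3. The B–C ester oxygen can therefore be supplied by the carboxylic acid of ring B acting as a nucleophile.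

## Retrosynthetic reasoning

The four O–benzyl bonds of the tetrabenzyl ether 18 are cut last, so that 19 arises by hydrogenolysis. This is the only deprotection in the route that touches the finished depside, and it is neutral, so both aryl esters and the methyl ester are expected to survive.

In 18 the bond between C4 of ring C and the ester oxygen is cut, together with the C3–H bond. This gives the A–B acid 8 as an oxygen nucleophile and the aryne 17, which is released from the silyl triflate 16. The cut is made here, and not at the acyl C–O bond, because the ring-B carbonyl is doubly ortho-substituted. In this direction the acid reacts through oxygen and its carbonyl carbon is never attacked. The O4 of the purchased ring C becomes the leaving group and is replaced by the acid oxygen. The forward step has to place the carboxylate on C4 and not C3, protonate C3 before the aryl anion can attack the new ester, and meet no O–H other than the carboxyl.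

The silyl triflate 16 is cut at its C3–Si and O4–S bonds and traced to the iodophenol 13 through the silyl ether 14 and the phenoxide 15. Halogen–lithium exchange next to an O-silyl group moves silicon from oxygen to carbon and leaves a phenoxide that is triflated in the same flask. An iodide is preferred because its exchange is fast enough to outrun attack on the hindered methyl ester.

Phenol 13 is traced through the acetal-protected ethers 12 and 11 to the iodo diol 10, and from there to methyl orsellinate 9. The benzyl group on O2 must be in place before silicon and triflate are introduced. A free O2 phenoxide beside the silylated C3, with triflate on C4, would itself trigger a silyl shift to oxygen and loss of triflate, releasing the aryne too early. Since O4 is the more reactive hydroxyl, it is masked temporarily as a methoxymethyl ether while O2 is benzylated. The C3–I bond is formed first, on the free diol under mildly basic aqueous conditions, where resorcinol-type phenolates are attacked at the carbon between the two oxygens. Bromination under neutral conditions is not relied on, because C5 is comparably activated there.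

The acid 8 is taken back to the aldehyde 7, so that the ring-B carboxyl is carried at the aldehyde oxidation level and needs no protecting group of its own. Aldehyde 7 comes from the phenol 6 and benzyl bromide 2. Phenol 6 is cut at the A–B acyl C–O bond into the ring-A acid 4 and the dihydroxy aldehyde 1. The classical direction is acceptable here because 4, through the mixed anhydride 5, ionises to an acylium ion stabilised by its ortho and para oxygens. That ion is linear and not subject to the steric shielding, and O4 of 1 is its only non-chelated hydroxyl.

Acid 4 is derived from the dibenzyl aldehyde 3, and 3 from 1 and two equivalents of 2, so rings A and B come from the same purchased aldehyde and ring C from 9.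

## Alternatives that were turned down

Alternative 1: Ring B is built by a formal [3+3] cyclocondensation, cutting its C3–C4 and C1–C6 bonds.
- **Forward step:** the bis(trimethylsilyl) dienol ether A1, in which the acetoacetyl unit is already esterified to O4 of ring C, and (E)-3-methoxybut-2-enoyl chloride A2 are combined with TiCl4. The terminal diene carbon is acylated, the central carbon condenses at the methoxy-bearing carbon with loss of methanol, and aromatisation gives the didepside phenol A3.
- **For:** the B–C ester exists before ring B is aromatic, so the hindered-carbonyl problem does not arise for that bond. Orsellinates are known to form this way from alkyl acetoacetates.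
- **Against:** A1 is the dienol ether of an aryl acetoacetate, a class whose enolates can expel the phenoxide as an acylketene forms. TiCl4 is a hard Lewis acid towards the aryl ester and the salicylate. If the terminal carbon attacks the β-carbon and not the acyl chloride, the 2,6-dihydroxy-4-methyl isomer results. A3 still lacks ring A, so a classical acylation with acid 4 follows, in the presence of three free phenols.
- **Comparison:** this route is stronger in that it needs no silyl triflate and forms the B–C ester at an unhindered stage. It spends its key step on a ring that can be bought, however, and is no shorter. The chosen plan buys all three rings and forms only the one difficult bond.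

Alternative 2: Ring B is assembled by a Danheiser benzannulation, cutting C1–C2, C2–C3 and C4–C5.
- **Forward step:** irradiation of the diazoketone A4 causes a Wolff rearrangement to a vinylketene. This adds to the siloxyalkyne A5 in a [2+2] sense, the cyclobutenone opens, and six-electron closure with tautomerisation gives the didepside A6.
- **For:** the connectivity is fixed by the mechanism. Ring B emerges with O2 free and O4 silylated, a cleaner differentiation than the chelation-based selectivity used in the chosen route.
- **Against:** A4 is an unsaturated diazoketone carrying an aryl ester and needs several steps and diazo chemistry. A5 is a sensitive reagent and the step is photochemical. After A6, three more operations remain (benzylation of O2, desilylation, acylation with acid 4), and the last is again the classical acylation.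
- **Comparison:** this route is stronger on regiochemical certainty and on oxygen differentiation in ring B. The chosen route is shorter, uses purchased rings, and has a thermal key step at room temperature that forms one bond.

Alternative 3: The B–C ester is cut at both the aryl–carbonyl C–C bond and the carbonyl–O bond, for a palladium-catalysed carbonylation.
- **Forward step:** the ring-B aryl iodide A7, carbon monoxide A8 and the 4-hydroxyl of methyl orsellinate 9 combine under Pd(OAc)2 and Xantphos with base to give the tri-O-benzyl tridepside A9.
- **For:** it is a three-component union in which ring C is used as purchased, with its chelated 2-hydroxyl unprotected. The hindered carbonyl is made from A8 and is never attacked as an acid derivative.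
- **Against:** the iodine of A7 lies between a benzyloxy and a methyl group, so the aroylpalladium intermediate is crowded and is intercepted only slowly by a weakly nucleophilic phenoxide. Direct C–O coupling or reduction can compete. Base and the phenoxide of 9 at the temperature required threaten the existing A–B ester of A7 by transesterification. Preparing A7 needs a clean iodination of an orcinol monoether that has three activated positions.
- **Comparison:** this route is at least as convergent and is clearly better on step economy for ring C, which the chosen route must elaborate over five steps. The chosen route avoids hot phenoxide and gas handling, exposes the A–B ester only to CsF at room temperature, and takes its regiochemistry from the benzyloxy group on C2.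

Key step: step 11

Assumption: 2,4-dihydroxy-6-methylbenzaldehyde 1, benzyl bromide 2 and methyl orsellinate 9 are taken as purchasable. Benzyl bromide is entered as a reactant wherever it is used; in step 1, where two benzyl groups are installed, the second equivalent is also entered as a reagent that adds atoms.

## Route

Step 1
Reactants: 1 2,4-dihydroxy-6-methylbenzaldehyde; 2 benzyl bromide
Product: 3 2,4-bis(benzyloxy)-6-methylbenzaldehyde
Conditions: BnBr (2.4 equiv), K2CO3, DMF, 60 °C
Reagents that add atoms: benzyl bromide, BrCc1ccccc1 (the second equivalent of 2; one benzyl group enters at each hydroxyl)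
Why: Double Williamson etherification that consumes two equivalents of 2; warming in DMF should also alkylate the formyl-chelated 2-hydroxyl after the more reactive 4-hydroxyl.

Step 2
Reactants: 3 2,4-bis(benzyloxy)-6-methylbenzaldehyde
Product: 4 2,4-bis(benzyloxy)-6-methylbenzoic acid
Conditions: NaClO2, NaH2PO4, 2-methyl-2-butene, t-BuOH–THF–H2O, 0 °C to rt
Reagents that add atoms: sodium chlorite, [Na+].[O-]Cl=O
Why: Pinnick oxidation; the buffered chlorite oxidises the hindered aldehyde, and 2-methyl-2-butene removes hypochlorous acid before it can chlorinate the electron-rich ring.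

Step 3
Reactants: 4 2,4-bis(benzyloxy)-6-methylbenzoic acid; 1 2,4-dihydroxy-6-methylbenzaldehyde
Product: 6 4-formyl-3-hydroxy-5-methylphenyl 2,4-bis(benzyloxy)-6-methylbenzoate, via mixed trifluoroacetic anhydride 5 (not isolated)
Conditions: (CF3CO)2O, toluene, rt
Reagents that add atoms: trifluoroacetic anhydride, O=C(OC(=O)C(F)(F)F)C(F)(F)F (its acyl group is carried only by intermediate 5)
Why: Depside esterification by the trifluoroacetic anhydride method; 5 ionises to a linear acylium ion stabilised by the ortho and para benzyloxy groups, so the flanking substituents do not block it. The 4-hydroxyl of 1 is the only one not held in a hydrogen bond to the formyl group and should be acylated selectively.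

Step 4
Reactants: 6 4-formyl-3-hydroxy-5-methylphenyl 2,4-bis(benzyloxy)-6-methylbenzoate; 2 benzyl bromide
Product: 7 3-(benzyloxy)-4-formyl-5-methylphenyl 2,4-bis(benzyloxy)-6-methylbenzoate
Conditions: BnBr, K2CO3, DMF, rt
Reagents that add atoms: none
Why: Williamson etherification of the remaining chelated phenol; the aryl ester is flanked by benzyloxy and methyl on its acyl side and should resist carbonate and phenoxide at room temperature.

Step 5
Reactants: 7 3-(benzyloxy)-4-formyl-5-methylphenyl 2,4-bis(benzyloxy)-6-methylbenzoate
Product: 8 2-(benzyloxy)-4-{[2,4-bis(benzyloxy)-6-methylbenzoyl]oxy}-6-methylbenzoic acid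
Conditions: NaClO2, NaH2PO4, 2-methyl-2-butene, t-BuOH–THF–H2O, rt
Reagents that add atoms: sodium chlorite, [Na+].[O-]Cl=O
Why: Pinnick oxidation under weakly acidic buffer, which should leave the aryl ester and the benzyl ethers untouched and frees the ring-B carboxyl without any deprotection step.

Step 6
Reactants: 9 methyl orsellinate (methyl 2,4-dihydroxy-6-methylbenzoate)
Product: 10 methyl 2,4-dihydroxy-3-iodo-6-methylbenzoate
Conditions: I2 (1.0 equiv), NaHCO3, THF–H2O, 0 °C
Reagents that add atoms: iodine, II
Why: Electrophilic iodination through the 4-phenolate; as with resorcinol under bicarbonate, attack is expected at the carbon between the two oxygens (C3). C5 is the more hindered position because it is flanked by the C6 methyl group.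

Step 7
Reactants: 10 methyl 2,4-dihydroxy-3-iodo-6-methylbenzoate
Product: 11 methyl 2-hydroxy-3-iodo-4-(methoxymethoxy)-6-methylbenzoate
Conditions: MOMCl (1.1 equiv), i-Pr2NEt, CH2Cl2, 0 °C to rt
Reagents that add atoms: chloromethyl methyl ether, COCCl
Why: Selective O-alkylation; the 2-hydroxyl is tied in a hydrogen bond to the ester carbonyl and is far less nucleophilic, so only the 4-O-methoxymethyl ether should form with an amine base.

Step 8
Reactants: 11 methyl 2-hydroxy-3-iodo-4-(methoxymethoxy)-6-methylbenzoate; 2 benzyl bromide
Product: 12 methyl 2-(benzyloxy)-3-iodo-4-(methoxymethoxy)-6-methylbenzoate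
Conditions: BnBr, K2CO3, DMF, 50 °C
Reagents that add atoms: none
Why: Williamson etherification of the chelated 2-hydroxyl under more forcing carbonate conditions; the acetal on O4 is inert to base, so the benzyl group can only go to O2.

Step 9
Reactants: 12 methyl 2-(benzyloxy)-3-iodo-4-(methoxymethoxy)-6-methylbenzoate
Product: 13 methyl 2-(benzyloxy)-4-hydroxy-3-iodo-6-methylbenzoate
Conditions: HCl (cat.), MeOH, 40 °C
Reagents that add atoms: none
Why: Acid-catalysed acetal exchange with methanol removes the methoxymethyl group; the benzyl ether, the aryl iodide and the methyl ester (in methanol) should be unaffected.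

Step 10
Reactants: 13 methyl 2-(benzyloxy)-4-hydroxy-3-iodo-6-methylbenzoate
Product: 16 methyl 2-(benzyloxy)-6-methyl-4-(trifluoromethylsulfonyloxy)-3-(trimethylsilyl)benzoate, via aryl trimethylsilyl ether 14 (not isolated), via lithium 2-silylphenoxide 15 (not isolated)
Conditions: a) (Me3Si)2NH, THF, 65 °C, then evaporation; b) n-BuLi (1.05 equiv), THF, −78 °C; c) Tf2O, −78 to 0 °C
Reagents that add atoms: hexamethyldisilazane, C[Si](C)(C)N[Si](C)(C)C; trifluoromethanesulfonic anhydride, O=S(=O)(OS(=O)(=O)C(F)(F)F)C(F)(F)F; n-butyllithium, [Li]CCCC (lithium is carried only by intermediate 15)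
Why: O-silylation, iodine–lithium exchange and retro-Brook rearrangement (1,3 shift of silicon from oxygen to carbon), then O-triflation of the phenoxide, the standard entry to 2-(trimethylsilyl)aryl triflates. Exchange of an aryl iodide flanked by two oxygens should outrun addition of n-BuLi to the doubly ortho-substituted methyl ester at −78 °C.

Step 11
Reactants: 8 2-(benzyloxy)-4-{[2,4-bis(benzyloxy)-6-methylbenzoyl]oxy}-6-methylbenzoic acid; 16 methyl 2-(benzyloxy)-6-methyl-4-(trifluoromethylsulfonyloxy)-3-(trimethylsilyl)benzoate
Product: 18 methyl 2-(benzyloxy)-4-{[2-(benzyloxy)-4-{[2,4-bis(benzyloxy)-6-methylbenzoyl]oxy}-6-methylbenzoyl]oxy}-6-methylbenzoate, via 3,4-aryne 17 (not isolated)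
Conditions: 16 (1.5 equiv), CsF (3 equiv), MeCN–toluene, 0 °C to rt
Reagents that add atoms: none
Why: Fluoride attacks the silicon of 16, negative charge builds on C3 and triflate leaves from C4, releasing the aryne 17. CsF also converts 8 into its cesium carboxylate, whose oxygen adds to C4, and the aryl anion left on C3 is protonated by the hydrogen fluoride formed or by a second molecule of 8. The closest known reaction is the O-arylation of arenecarboxylic acids by arynes generated from 2-(trimethylsilyl)aryl triflates with CsF in acetonitrile at room temperature. No ring is closed and no stereocentre is formed. The step needs regioselectivity for C4: the benzyloxy group on C2 withdraws inductively and distorts the aryne so that the nucleophile enters at the remote carbon and the charge develops on C3 beside oxygen, while C5 carries only hydrogen and exerts no opposing effect. It also needs protonation of C3 to win over a 1,3 acyl shift onto that carbon; the shift would pass through a four-membered transition state onto a carbonyl flanked by benzyloxy and methyl, and the low temperature disfavours it further. Every phenol is benzylated, so the carboxyl is the only O–H nucleophile offered to the aryne, and the benzyl group on O2 of 16 also rules out a premature silyl shift to oxygen. The A–B aryl ester and the methyl ester are hindered and should be inert to CsF in acetonitrile.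

Step 12
Reactants: 18 methyl 2-(benzyloxy)-4-{[2-(benzyloxy)-4-{[2,4-bis(benzyloxy)-6-methylbenzoyl]oxy}-6-methylbenzoyl]oxy}-6-methylbenzoate
Product: 19 methyl 4-{[4-{[2,4-dihydroxy-6-methylbenzoyl]oxy}-2-hydroxy-6-methylbenzoyl]oxy}-2-hydroxy-6-methylbenzoate
Conditions: H2 (1 atm), 10% Pd/C, EtOAc, rt
Reagents that add atoms: none
Why: Hydrogenolysis of four aryl benzyl ethers; aryl esters and the methyl ester are not reduced, and the aprotic solvent avoids transesterification of the depside bonds.

## Compound list

1 | 2,4-dihydroxy-6-methylbenzaldehyde | Cc1cc(O)cc(O)c1C=O | starting material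
2 | benzyl bromide | BrCc1ccccc1 | starting material
3 | 2,4-bis(benzyloxy)-6-methylbenzaldehyde | Cc1cc(OCc2ccccc2)cc(OCc2ccccc2)c1C=O | intermediate
4 | 2,4-bis(benzyloxy)-6-methylbenzoic acid | Cc1cc(OCc2ccccc2)cc(OCc2ccccc2)c1C(=O)O | intermediate
5 | 2,4-bis(benzyloxy)-6-methylbenzoic trifluoroacetic anhydride (not isolated) | Cc1cc(OCc2ccccc2)cc(OCc2ccccc2)c1C(=O)OC(=O)C(F)(F)F | intermediate
6 | 4-formyl-3-hydroxy-5-methylphenyl 2,4-bis(benzyloxy)-6-methylbenzoate | Cc1cc(OC(=O)c2c(C)cc(OCc3ccccc3)cc2OCc2ccccc2)cc(O)c1C=O | intermediate
7 | 3-(benzyloxy)-4-formyl-5-methylphenyl 2,4-bis(benzyloxy)-6-methylbenzoate | Cc1cc(OC(=O)c2c(C)cc(OCc3ccccc3)cc2OCc2ccccc2)cc(OCc2ccccc2)c1C=O | intermediate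
8 | 2-(benzyloxy)-4-{[2,4-bis(benzyloxy)-6-methylbenzoyl]oxy}-6-methylbenzoic acid (A–B acid) | OC(=O)c1c(C)cc(OC(=O)c2c(C)cc(OCc3ccccc3)cc2OCc2ccccc2)cc1OCc1ccccc1 | intermediate
9 | methyl orsellinate (methyl 2,4-dihydroxy-6-methylbenzoate) | COC(=O)c1c(C)cc(O)cc1O | starting material
10 | methyl 2,4-dihydroxy-3-iodo-6-methylbenzoate | COC(=O)c1c(C)cc(O)c(I)c1O | intermediate
11 | methyl 2-hydroxy-3-iodo-4-(methoxymethoxy)-6-methylbenzoate | COCOc1cc(C)c(C(=O)OC)c(O)c1I | intermediate
12 | methyl 2-(benzyloxy)-3-iodo-4-(methoxymethoxy)-6-methylbenzoate | COCOc1cc(C)c(C(=O)OC)c(OCc2ccccc2)c1I | intermediate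
13 | methyl 2-(benzyloxy)-4-hydroxy-3-iodo-6-methylbenzoate | COC(=O)c1c(C)cc(O)c(I)c1OCc1ccccc1 | intermediate
14 | methyl 2-(benzyloxy)-3-iodo-6-methyl-4-(trimethylsilyloxy)benzoate (not isolated) | COC(=O)c1c(C)cc(O[Si](C)(C)C)c(I)c1OCc1ccccc1 | intermediate
15 | lithium 3-(benzyloxy)-4-(methoxycarbonyl)-5-methyl-2-(trimethylsilyl)phenoxide (not isolated) | [Li+].COC(=O)c1c(C)cc([O-])c([Si](C)(C)C)c1OCc1ccccc1 | intermediate
16 | methyl 2-(benzyloxy)-6-methyl-4-(trifluoromethylsulfonyloxy)-3-(trimethylsilyl)benzoate | COC(=O)c1c(C)cc(OS(=O)(=O)C(F)(F)F)c([Si](C)(C)C)c1OCc1ccccc1 | intermediate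
17 | methyl 2-(benzyloxy)-3,4-didehydro-6-methylbenzoate (aryne, not isolated) | COC(=O)C1=C(OCc2ccccc2)C#CC=C1C | intermediate
18 | methyl 2-(benzyloxy)-4-{[2-(benzyloxy)-4-{[2,4-bis(benzyloxy)-6-methylbenzoyl]oxy}-6-methylbenzoyl]oxy}-6-methylbenzoate (tetra-O-benzyl tridepside) | COC(=O)c1c(C)cc(OC(=O)c2c(C)cc(OC(=O)c3c(C)cc(OCc4ccccc4)cc3OCc3ccccc3)cc2OCc2ccccc2)cc1OCc1ccccc1 | intermediate
19 | methyl 4-{[4-{[2,4-dihydroxy-6-methylbenzoyl]oxy}-2-hydroxy-6-methylbenzoyl]oxy}-2-hydroxy-6-methylbenzoate | COC(=O)c1c(C)cc(OC(=O)c2c(C)cc(OC(=O)c3c(C)cc(O)cc3O)cc2O)cc1O | target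

## Step count and least certain steps

Total: 12 steps. Longest linear sequence: 7 steps (steps 1 to 5, 11 and 12; the ring-C branch, steps 6 to 10, 11 and 12, is equally long).

**Step 11 (key step).** The most likely failures are these:
- addition of the carboxylate at C3 if the directing effect of the benzyloxy group is weaker than expected in this tetrasubstituted aryne;
- a 1,3 acyl shift of the aryl anion onto C3 in place of protonation;
- consumption of the aryne by side reactions, because the hindered carboxylate adds slowly.

Fallback: starting from 8, the acid would be activated with trifluoroacetic anhydride in toluene and used to acylate the free 4-hydroxyl of 9, giving methyl 4-{[2-(benzyloxy)-4-{[2,4-bis(benzyloxy)-6-methylbenzoyl]oxy}-6-methylbenzoyl]oxy}-2-hydroxy-6-methylbenzoate F1. Hydrogenolysis of its three benzyl ethers under the conditions of step 12 rejoins the route at 19. This gives up the aryne bond formation and accepts a classical acylation through the acylium ion of ring B.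

**Step 6.** Iodination may occur at C5 as well as C3, or twice, because both positions are activated by two oxygens and the preference for C3 rests on analogy with simpler resorcinols. Fallback: starting from 9, exhaustive iodination with excess I2 and NaHCO3 would give methyl 2,4-dihydroxy-3,5-diiodo-6-methylbenzoate F2, for which no regiochemical question arises. The operations of steps 7 to 9 would then give methyl 2-hydroxy-3,5-diiodo-4-(methoxymethoxy)-6-methylbenzoate F3, methyl 2-(benzyloxy)-3,5-diiodo-4-(methoxymethoxy)-6-methylbenzoate F4 and methyl 2-(benzyloxy)-4-hydroxy-3,5-diiodo-6-methylbenzoate F5. Silylation would give methyl 2-(benzyloxy)-3,5-diiodo-6-methyl-4-(trimethylsilyloxy)benzoate F6. One equivalent of n-BuLi should exchange the iodine on C3, the one flanked by two oxygens, and silyl migration would give lithium 3-(benzyloxy)-6-iodo-4-(methoxycarbonyl)-5-methyl-2-(trimethylsilyl)phenoxide F7. Tf2O would convert this to methyl 2-(benzyloxy)-5-iodo-6-methyl-4-(trifluoromethylsulfonyloxy)-3-(trimethylsilyl)benzoate F8. Radical reduction of the remaining aryl iodide with Bu3SnH and azobisisobutyronitrile in toluene at 80 °C rejoins the route at 16. The choice between C3 and C5 is thereby moved from an electrophilic substitution to a halogen–lithium exchange, in which the carbanion between two oxygens is clearly favoured.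

**Step 10.** n-BuLi or the aryllithium may add to the methyl ester, or abstract a benzylic proton from the C6 methyl or the benzyl ether, before the silyl shift is complete; this would lead to loss of iodine without C-silylation. Fallback without organolithium: starting from 13, pivaloylation (pivaloyl chloride, pyridine) would give methyl 2-(benzyloxy)-3-iodo-6-methyl-4-(pivaloyloxy)benzoate F9. Palladium-catalysed silylation with hexamethyldisilane (Pd2(dba)3, 2-(di-tert-butylphosphino)biphenyl, LiOAc, DMF, 100 °C) would give methyl 2-(benzyloxy)-6-methyl-4-(pivaloyloxy)-3-(trimethylsilyl)benzoate F10. Brief treatment with NaOMe in MeOH at 0 °C would give methyl 2-(benzyloxy)-4-hydroxy-6-methyl-3-(trimethylsilyl)benzoate F11. Acid is avoided at this stage because the arylsilane between two oxygens is prone to protodesilylation. Triflation with Tf2O and pyridine rejoins the route at 16.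

**Step 3.** The acylium ion may attack a ring carbon of the electron-rich aldehyde 1 (Friedel–Crafts acylation), acylate both hydroxyls, or lose its ortho benzyl group. Fallback: the hydroxyls are differentiated by protection before coupling. Starting from 1, selective 4-O-alkylation (MOMCl, i-Pr2NEt) would give 2-hydroxy-4-(methoxymethoxy)-6-methylbenzaldehyde F12. Benzylation with 2 and K2CO3 would give 2-(benzyloxy)-4-(methoxymethoxy)-6-methylbenzaldehyde F13, and HCl in MeOH followed by aqueous work-up would give 2-(benzyloxy)-4-hydroxy-6-methylbenzaldehyde F14. Acid 4 would be converted with oxalyl chloride and catalytic DMF into 2,4-bis(benzyloxy)-6-methylbenzoyl chloride F15. Coupling of F14 with F15 (Et3N, catalytic 4-dimethylaminopyridine, CH2Cl2) rejoins the route at 7, bypassing 6. The phenoxide is then acylated on oxygen under basic conditions in which ring acylation is not expected.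

## Further compounds

F1 | step 11 | methyl 4-{[2-(benzyloxy)-4-{[2,4-bis(benzyloxy)-6-methylbenzoyl]oxy}-6-methylbenzoyl]oxy}-2-hydroxy-6-methylbenzoate | COC(=O)c1c(C)cc(OC(=O)c2c(C)cc(OC(=O)c3c(C)cc(OCc4ccccc4)cc3OCc3ccccc3)cc2OCc2ccccc2)cc1O
F2 | step 6 | methyl 2,4-dihydroxy-3,5-diiodo-6-methylbenzoate | COC(=O)c1c(C)c(I)c(O)c(I)c1O
F3 | step 6 | methyl 2-hydroxy-3,5-diiodo-4-(methoxymethoxy)-6-methylbenzoate | COCOc1c(I)c(C)c(C(=O)OC)c(O)c1I
F4 | step 6 | methyl 2-(benzyloxy)-3,5-diiodo-4-(methoxymethoxy)-6-methylbenzoate | COCOc1c(I)c(C)c(C(=O)OC)c(OCc2ccccc2)c1I
F5 | step 6 | methyl 2-(benzyloxy)-4-hydroxy-3,5-diiodo-6-methylbenzoate | COC(=O)c1c(C)c(I)c(O)c(I)c1OCc1ccccc1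
F6 | step 6 | methyl 2-(benzyloxy)-3,5-diiodo-6-methyl-4-(trimethylsilyloxy)benzoate | COC(=O)c1c(C)c(I)c(O[Si](C)(C)C)c(I)c1OCc1ccccc1
F7 | step 6 | lithium 3-(benzyloxy)-6-iodo-4-(methoxycarbonyl)-5-methyl-2-(trimethylsilyl)phenoxide | [Li+].COC(=O)c1c(C)c(I)c([O-])c([Si](C)(C)C)c1OCc1ccccc1
F8 | step 6 | methyl 2-(benzyloxy)-5-iodo-6-methyl-4-(trifluoromethylsulfonyloxy)-3-(trimethylsilyl)benzoate | COC(=O)c1c(C)c(I)c(OS(=O)(=O)C(F)(F)F)c([Si](C)(C)C)c1OCc1ccccc1
F9 | step 10 | methyl 2-(benzyloxy)-3-iodo-6-methyl-4-(pivaloyloxy)benzoate | COC(=O)c1c(C)cc(OC(=O)C(C)(C)C)c(I)c1OCc1ccccc1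
F10 | step 10 | methyl 2-(benzyloxy)-6-methyl-4-(pivaloyloxy)-3-(trimethylsilyl)benzoate | COC(=O)c1c(C)cc(OC(=O)C(C)(C)C)c([Si](C)(C)C)c1OCc1ccccc1
F11 | step 10 | methyl 2-(benzyloxy)-4-hydroxy-6-methyl-3-(trimethylsilyl)benzoate | COC(=O)c1c(C)cc(O)c([Si](C)(C)C)c1OCc1ccccc1
F12 | step 3 | 2-hydroxy-4-(methoxymethoxy)-6-methylbenzaldehyde | COCOc1cc(C)c(C=O)c(O)c1
F13 | step 3 | 2-(benzyloxy)-4-(methoxymethoxy)-6-methylbenzaldehyde | COCOc1cc(C)c(C=O)c(OCc2ccccc2)c1
F14 | step 3 | 2-(benzyloxy)-4-hydroxy-6-methylbenzaldehyde | Cc1cc(O)cc(OCc2ccccc2)c1C=O
F15 | step 3 | 2,4-bis(benzyloxy)-6-methylbenzoyl chloride | Cc1cc(OCc2ccccc2)cc(OCc2ccccc2)c1C(Cl)=O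
A1 | alternative 1 | methyl 4-{[1,3-bis(trimethylsilyloxy)buta-1,3-dien-1-yl]oxy}-6-methyl-2-(trimethylsilyloxy)benzoate | C=C(O[Si](C)(C)C)C=C(O[Si](C)(C)C)Oc1cc(C)c(C(=O)OC)c(O[Si](C)(C)C)c1
A2 | alternative 1 | (E)-3-methoxybut-2-enoyl chloride | CO/C(C)=C/C(Cl)=O
A3 | alternative 1 | methyl 4-[(2,4-dihydroxy-6-methylbenzoyl)oxy]-2-hydroxy-6-methylbenzoate | COC(=O)c1c(C)cc(OC(=O)c2c(C)cc(O)cc2O)cc1O
A4 | alternative 2 | methyl 2-(benzyloxy)-4-{[(2E)-5-diazo-3-methyl-4-oxopent-2-enoyl]oxy}-6-methylbenzoate | COC(=O)c1c(C)cc(OC(=O)/C=C(\C)C(=O)C=[N+]=[N-])cc1OCc1ccccc1
A5 | alternative 2 | (triisopropylsilyloxy)acetylene | C#CO[Si](C(C)C)(C(C)C)C(C)C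
A6 | alternative 2 | methyl 2-(benzyloxy)-4-{[2-hydroxy-6-methyl-4-(triisopropylsilyloxy)benzoyl]oxy}-6-methylbenzoate | COC(=O)c1c(C)cc(OC(=O)c2c(C)cc(O[Si](C(C)C)(C(C)C)C(C)C)cc2O)cc1OCc1ccccc1
A7 | alternative 3 | 3-(benzyloxy)-4-iodo-5-methylphenyl 2,4-bis(benzyloxy)-6-methylbenzoate | Cc1cc(OC(=O)c2c(C)cc(OCc3ccccc3)cc2OCc2ccccc2)cc(OCc2ccccc2)c1I
A8 | alternative 3 | carbon monoxide | [C-]#[O+]
A9 | alternative 3 | methyl 4-{[2-(benzyloxy)-4-{[2,4-bis(benzyloxy)-6-methylbenzoyl]oxy}-6-methylbenzoyl]oxy}-2-hydroxy-6-methylbenzoate | COC(=O)c1c(C)cc(OC(=O)c2c(C)cc(OC(=O)c3c(C)cc(OCc4ccccc4)cc3OCc3ccccc3)cc2OCc2ccccc2)cc1O
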